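**Plan**
Labels: flavone 1 has rings A (benzo), C (pyranone) and B (4-methoxyphenyl). Flavone 2 has rings D (benzo), F (pyranone) and E (the para-phenylene that holds the ether oxygen).
First cut: C4–C4a and O1–C2 of ring F. Ring D carries oxygen on C5, C7 and C8a (O1) in a 1,3,5 array, has 5-OH and 7-OH free and H on C6 and C8, so it is phloroglucinol, whose three C–H carbons are equivalent. What remains is an ethyl aroylacetate on ring E.
Further cuts: the CH2–CO2Et bond of that keto ester (diethyl carbonate), the O–C bond from the ether oxygen to ring E (4'-fluoroacetophenone), and the C8–O bond on ring A (persulfate).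
Forward: rings A, B and C are bought together as apigenin 7,4'-dimethyl ether. O8, ring E and the ester carbon are then added in that order. Ring D arrives last, and ring F is the only ring closed in the route. No protecting group is used.
Stereochemistry: the target has no stereocentre and no configurable double bond, so nothing has to be set.

Key step: step 4

Assumption: apigenin 7,4'-dimethyl ether is taken as a catalogue compound. Phloroglucinol is used anhydrous (the dihydrate is dried at 110 °C in vacuo), because water in the melt would cleave the keto ester.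

**Step 1**
Reactants: 1 5-hydroxy-7-methoxy-2-(4-methoxyphenyl)-4H-chromen-4-one (apigenin 7,4'-dimethyl ether)
Product: 3 5,8-dihydroxy-7-methoxy-2-(4-methoxyphenyl)-4H-chromen-4-one, via potassium flavon-8-yl sulfate 2 (not isolated)
Conditions: K2S2O8 (1.2 equiv), aq KOH, pyridine, 15–20 °C, 24 h; HCl to pH 4, unchanged 1 filtered off for recycling; then conc. HCl, 90 °C, N2
Reagents that add atoms: potassium peroxydisulfate, [K+].[K+].[O-]S(=O)(=O)OOS(=O)(=O)[O-]
Why: This is an Elbs persulfate oxidation, in which the 5-phenoxide attacks a peroxide oxygen of peroxydisulfate through its para carbon (here the unsubstituted C8) to give aryl sulfate 2, and hot dilute acid then cleaves the S–O bond to free the 8-hydroxyl, a sequence long used to convert 5-hydroxyflavones into 5,8-dihydroxyflavones.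

**Step 2**
Reactants: 3 5,8-dihydroxy-7-methoxy-2-(4-methoxyphenyl)-4H-chromen-4-one; 4 4'-fluoroacetophenone
Product: 5 8-(4-acetylphenoxy)-5-hydroxy-7-methoxy-2-(4-methoxyphenyl)-4H-chromen-4-one
Conditions: 4 (1.5 equiv), K2CO3 (1.5 equiv), degassed DMSO, 120 °C, Ar
Reagents that add atoms: none
Why: This is a nucleophilic aromatic substitution through a Meisenheimer adduct stabilised by the para acetyl group, and it should take place at O8 alone because the 5-OH is hydrogen-bonded to the C4 carbonyl and its anion is a delocalised, peri-hindered vinylogous carboxylate (the same bias that allows O8-selective alkylation of 5,8-dihydroxyflavones), while exclusion of air keeps the hydroquinone from oxidising.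

**Step 3**
Reactants: 5 8-(4-acetylphenoxy)-5-hydroxy-7-methoxy-2-(4-methoxyphenyl)-4H-chromen-4-one; 6 diethyl carbonate
Product: 7 ethyl 3-(4-{[5-hydroxy-7-methoxy-2-(4-methoxyphenyl)-4-oxo-4H-chromen-8-yl]oxy}phenyl)-3-oxopropanoate
Conditions: NaH (4 equiv), 6 (10 equiv), THF, reflux; cold 1 M HCl
Reagents that add atoms: diethyl carbonate (6), CCOC(=O)OCC
Why: This is a crossed Claisen condensation in which the non-enolisable carbonate can act only as acceptor, deprotonation of the product drives the equilibrium, and the 5-OH, held as its sodium phenoxide by the extra base, lowers the electrophilicity of ring C towards ethoxide and is regenerated from any transient aryl carbonate because phenoxide is the better leaving group.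

**Step 4**
Reactants: 7 ethyl 3-(4-{[5-hydroxy-7-methoxy-2-(4-methoxyphenyl)-4-oxo-4H-chromen-8-yl]oxy}phenyl)-3-oxopropanoate; 8 phloroglucinol (benzene-1,3,5-triol)
Product: 11 8-[4-(5,7-dihydroxy-4-oxo-4H-chromen-2-yl)phenoxy]-5-hydroxy-7-methoxy-2-(4-methoxyphenyl)-4H-chromen-4-one (target CNP0259871.0), via aroylketene 9 (not isolated), via 1,3-diketone 10 (not isolated)
Conditions: 8 (3 equiv, anhydrous), neat melt, 240 °C, slow N2 sweep; cooled, triturated with hot water to remove 8, chromatography
Reagents that add atoms: none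
Why: Above about 200 °C the enol form of 7 expels ethanol to give aroylketene 9, which the very electron-rich ring of 8 captures at carbon (directly, or at oxygen followed by an O-to-C acyl shift), so that the former ester carbon becomes C4 bonded to C4a in diketone 10. An ortho hydroxyl of 10 then adds to the aryl ketone carbonyl in a 6-exo-trig closure and the hemiketal loses water, which forms O1–C2 and completes ring F. The closest known reaction is the Mentzer pyrone synthesis itself, the solvent-free fusion of phloroglucinol with ethyl aroylacetates that gives 5,7-dihydroxyflavones. No stereocentre is created. The step needs chromone rather than coumarin closure, which is secured by the absence of any acid that would activate the ketone for a Pechmann-type attack by the ring carbon, and it needs no positional control because the three C–H carbons of 8 and the two ortho hydroxyls of 10 are equivalent. Within 7 the only other phenol is the chelated 5-OH on the carbonyl-deactivated ring A, which cannot compete with a threefold excess of 8, and that excess together with the gas sweep also holds back ketene dimerisation, a second annulation on ring D and hydrolytic loss of the ester.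

**Compound list**
1 | 5-hydroxy-7-methoxy-2-(4-methoxyphenyl)-4H-chromen-4-one | COc1ccc(-c2cc(=O)c3c(O)cc(OC)cc3o2)cc1 | starting material
2 | potassium 5-hydroxy-7-methoxy-2-(4-methoxyphenyl)-4-oxo-4H-chromen-8-yl sulfate | COc1ccc(-c2cc(=O)c3c(O)cc(OC)c(OS(=O)(=O)[O-])c3o2)cc1.[K+] | intermediate
3 | 5,8-dihydroxy-7-methoxy-2-(4-methoxyphenyl)-4H-chromen-4-one | COc1ccc(-c2cc(=O)c3c(O)cc(OC)c(O)c3o2)cc1 | intermediate
4 | 4'-fluoroacetophenone | CC(=O)c1ccc(F)cc1 | starting material
5 | 8-(4-acetylphenoxy)-5-hydroxy-7-methoxy-2-(4-methoxyphenyl)-4H-chromen-4-one | COc1ccc(-c2cc(=O)c3c(O)cc(OC)c(Oc4ccc(C(C)=O)cc4)c3o2)cc1 | intermediate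
6 | diethyl carbonate | CCOC(=O)OCC | starting material
7 | ethyl 3-(4-{[5-hydroxy-7-methoxy-2-(4-methoxyphenyl)-4-oxo-4H-chromen-8-yl]oxy}phenyl)-3-oxopropanoate | CCOC(=O)CC(=O)c1ccc(Oc2c(OC)cc(O)c3c(=O)cc(-c4ccc(OC)cc4)oc23)cc1 | intermediate
8 | phloroglucinol | Oc1cc(O)cc(O)c1 | starting material
9 | 3-(4-{[5-hydroxy-7-methoxy-2-(4-methoxyphenyl)-4-oxo-4H-chromen-8-yl]oxy}phenyl)-3-oxoprop-1-en-1-one (aroylketene) | O=C=CC(=O)c1ccc(Oc2c(OC)cc(O)c3c(=O)cc(-c4ccc(OC)cc4)oc23)cc1 | intermediate
10 | 1-(4-{[5-hydroxy-7-methoxy-2-(4-methoxyphenyl)-4-oxo-4H-chromen-8-yl]oxy}phenyl)-3-(2,4,6-trihydroxyphenyl)propane-1,3-dione | O=C(CC(=O)c1ccc(Oc2c(OC)cc(O)c3c(=O)cc(-c4ccc(OC)cc4)oc23)cc1)c1c(O)cc(O)cc1O | intermediate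
11 | 8-[4-(5,7-dihydroxy-4-oxo-4H-chromen-2-yl)phenoxy]-5-hydroxy-7-methoxy-2-(4-methoxyphenyl)-4H-chromen-4-one | COc1ccc(-c2cc(=O)c3c(O)cc(OC)c(Oc4ccc(-c5cc(=O)c6c(O)cc(O)cc6o5)cc4)c3o2)cc1 | target

Total step count: 4. Longest linear sequence: 4 (1 → 3 → 5 → 7 → 11).

**Steps most likely to fail**

Step 4.
- What may go wrong: the water released by the reaction may hydrolyse and decarboxylate the keto ester before acylation occurs. The ketene may self-condense, the closure may go in the coumarin sense, or ring C may open at 240 °C and reclose onto the other oxygen.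
- Fallback: ring F is built by the chalcone route, which forms C2–C3 and O1–C2 instead. It sets out from 3 and returns at 11.
- Hydroquinone 3 is arylated with 4-fluorobenzaldehyde (K2CO3, DMF, 90 °C, Ar) to 4-{[5-hydroxy-7-methoxy-2-(4-methoxyphenyl)-4-oxo-4H-chromen-8-yl]oxy}benzaldehyde F1.
- Claisen–Schmidt condensation with commercial 2'-hydroxy-4',6'-bis(methoxymethoxy)acetophenone (KOH, EtOH, rt) should give the (E)-2'-hydroxy-4',6'-bis(methoxymethoxy)-4-(flavon-8-yloxy)chalcone F2.
- I2 (cat.) in DMSO at 120 °C closes and dehydrogenates this to the 5,7-bis(methoxymethyl) ether of the target F3. Partial acetal loss at this stage does no harm.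
- HCl in MeOH/THF at 50 °C removes both acetals and delivers 11.

Step 2.
- What may go wrong: the hydroquinone anion may be oxidised by air, the doubly ortho-flanked 8-phenoxide may attack slowly at the temperature the fluoroketone requires, and the ketone may undergo aldol self-condensation under carbonate.
- Fallback: addition–elimination is replaced by ligand coupling at trivalent iodine, which runs near room temperature and tolerates hindered phenols. It sets out from 3 and returns at 5.
- 4'-Iodoacetophenone is oxidised and coupled in one pot (mCPBA, TsOH·H2O, MeCN, 75 °C; then 1,3,5-trimethoxybenzene) to (4-acetylphenyl)(2,4,6-trimethoxyphenyl)iodonium tosylate F4.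
- Treating 3 with F4 and K2CO3 in MeCN at 40 °C under argon should transfer the electron-poor aryl group to O8 and give 5.

Step 1.
- What may go wrong: conversion may be low and over-oxidation may occur, both typical of persulfate hydroxylation, and the potassium phenoxide may dissolve poorly.
- Fallback: the polarity of the ether formation is reversed, so no 8-hydroxyl is needed. It sets out from 1 and returns at 5, bypassing 3 and steps 1 and 2.
- Methylation of the chelated hydroxyl (MeI, K2CO3, DMF, 60 °C) gives 5,7-dimethoxy-2-(4-methoxyphenyl)-4H-chromen-4-one F5.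
- Electrophilic iodination (NIS, cat. CF3CO2H, MeCN) should go to C8, the usual site in 5,7-dialkoxyflavones, and give the 8-iodo-5,7,4'-trimethoxyflavone F6.
- Ullmann ether coupling with 4'-hydroxyacetophenone (CuI, N,N-dimethylglycine, Cs2CO3, dioxane, 100 °C) gives 8-(4-acetylphenoxy)-5,7-dimethoxy-2-(4-methoxyphenyl)-4H-chromen-4-one F7.
- BCl3 (CH2Cl2, −78 to 0 °C), chelated to the C4 carbonyl, cleaves only the 5-methyl ether and gives 5.

**Further compounds**
F1 | step 4 | 4-{[5-hydroxy-7-methoxy-2-(4-methoxyphenyl)-4-oxo-4H-chromen-8-yl]oxy}benzaldehyde | O=Cc1ccc(Oc2c(OC)cc(O)c3c(=O)cc(-c4ccc(OC)cc4)oc23)cc1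
F2 | step 4 | (E)-1-[2-hydroxy-4,6-bis(methoxymethoxy)phenyl]-3-(4-{[5-hydroxy-7-methoxy-2-(4-methoxyphenyl)-4-oxo-4H-chromen-8-yl]oxy}phenyl)prop-2-en-1-one | COCOc1cc(O)c(C(=O)/C=C/c2ccc(Oc3c(OC)cc(O)c4c(=O)cc(-c5ccc(OC)cc5)oc34)cc2)c(OCOC)c1
F3 | step 4 | 8-{4-[5,7-bis(methoxymethoxy)-4-oxo-4H-chromen-2-yl]phenoxy}-5-hydroxy-7-methoxy-2-(4-methoxyphenyl)-4H-chromen-4-one | COCOc1cc(OCOC)c2c(=O)cc(-c3ccc(Oc4c(OC)cc(O)c5c(=O)cc(-c6ccc(OC)cc6)oc45)cc3)oc2c1
F4 | step 2 | (4-acetylphenyl)(2,4,6-trimethoxyphenyl)iodonium 4-methylbenzenesulfonate | CC(=O)c1ccc([I+]c2c(OC)cc(OC)cc2OC)cc1.Cc1ccc(S(=O)(=O)[O-])cc1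
F5 | step 1 | 5,7-dimethoxy-2-(4-methoxyphenyl)-4H-chromen-4-one | COc1ccc(-c2cc(=O)c3c(OC)cc(OC)cc3o2)cc1
F6 | step 1 | 8-iodo-5,7-dimethoxy-2-(4-methoxyphenyl)-4H-chromen-4-one | COc1ccc(-c2cc(=O)c3c(OC)cc(OC)c(I)c3o2)cc1
F7 | step 1 | 8-(4-acetylphenoxy)-5,7-dimethoxy-2-(4-methoxyphenyl)-4H-chromen-4-one | COc1ccc(-c2cc(=O)c3c(OC)cc(OC)c(Oc4ccc(C(C)=O)cc4)c3o2)cc1
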